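**Retrosynthetic overview**

1. Last operations: the C1′ hydroxyl is unmasked (MOM ether), and before that the alkenyl tail is completed by hydroboration of a side-chain vinyl group and alkyl–alkyl Suzuki–Miyaura coupling with 7-bromohept-1-ene, so the terminal alkene enters late and never meets an oxidant.
2. Key disconnection: the O1–C2 bond of the oxolane and the C3 stearate are made together from an acyclic 1,2,4-triol and trimethyl orthostearate. A temporary 1,3-dioxolane ring over the C2 and C3 oxygens (orthoester, then 2-heptadecyl-1,3-dioxolan-2-ylium ion) is opened at C2 by the C5 oxygen with inversion. Ring order: temporary dioxolane first, then the oxolane, the only ring of the target.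
3. Enabling feature: on the oxolane the C2 pentyl and C3 stearoyloxy groups are cis, so the O1–C2 bond lies anti to the C3–O bond, and O1 (on C5) is 1,3 to the C3 oxygen through C4H2. This is the pattern left by backside opening of a cis-4,5-disubstituted acyloxonium ion by a γ-hydroxyl.
4. The triol comes from 2-deoxy-D-ribose (its C3 and C4 become oxolane C3 and, after the inversion, C2; its C2 is C4; its C1 becomes C5), a butyl Grignard reagent, and a (Z)-γ-alkoxyallylboration that sets oxolane C5 and C1′ and leaves only the C5 hydroxyl free.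

Key step: step 9

Remark on the chemistry: locants C-1 to C-19 in the text are those of the nonadecene backbone of the target (oxolane C2 = C-6, C3 = C-7, C4 = C-8, C5 = C-9, C1′ = C-10); hemiacetal 1 is drawn open-chain; 16 is drawn as the monocyclic 2-methoxy-1,3-dioxolane, and a bicyclic orthoester that includes O-9 would ionise to the same cation 17.

**Route**

Step 1
Reactants: 1 2-deoxy-D-ribose
Product: 2 (2R,3S)-4-(1,3-dithian-2-yl)butane-1,2,3-triol
Conditions: HS(CH2)3SH, conc. aq. HCl, 0 °C → rt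
Reagents that add atoms: propane-1,3-dithiol, SCCCS
Why: Acid-catalysed dithioacetalisation opens the hemiacetal to an acyclic chain, masks C-9 as a 1,3-dithiane and frees the three hydroxyls without touching a stereocentre.

Step 2
Reactants: 2 (2R,3S)-4-(1,3-dithian-2-yl)butane-1,2,3-triol
Product: 4 (1S)-2-(1,3-dithian-2-yl)-1-[(2R)-oxiran-2-yl]ethan-1-ol, via primary tosylate 3 (not isolated)
Conditions: TsCl (1.05 equiv), pyridine, CH2Cl2, −20 °C; then K2CO3, MeOH, 0 °C
Reagents that add atoms: p-toluenesulfonyl chloride, Cc1ccc(cc1)S(Cl)(=O)=O (its tosyl group is in intermediate 3 only and leaves again on closure to 4)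
Why: Selective sulfonylation of the primary hydroxyl followed by Williamson closure by the neighbouring C-6 oxygen (3-exo-tet) should give the terminal epoxide with retention at C-6, because only the O–C-5 bond is made.

Step 3
Reactants: 4 (1S)-2-(1,3-dithian-2-yl)-1-[(2R)-oxiran-2-yl]ethan-1-ol; 5 n-butylmagnesium chloride
Product: 6 (2S,3R)-1-(1,3-dithian-2-yl)octane-2,3-diol
Conditions: n-BuMgCl (3 equiv), CuBr·SMe2 (10 mol%), THF, −40 → −10 °C; aq. NH4Cl
Reagents that add atoms: none
Why: Copper-catalysed Grignard opening of the terminal epoxide at its unsubstituted carbon (SN2) completes the pentyl chain and leaves both carbinol centres untouched, so the erythro (6R,7S) diol of the sugar is kept.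

Step 4
Reactants: 6 (2S,3R)-1-(1,3-dithian-2-yl)octane-2,3-diol
Product: 7 2-{[(4S,5R)-2,2-dimethyl-5-pentyl-1,3-dioxolan-4-yl]methyl}-1,3-dithiane
Conditions: Me2C(OMe)2, PPTS (cat.), CH2Cl2, rt
Reagents that add atoms: 2,2-dimethoxypropane, COC(C)(C)OC
Why: Acid-catalysed ketal exchange protects the vicinal diol as its cis-dioxolane (acetonide) for the two steps in which C-9 is an aldehyde.

Step 5
Reactants: 7 2-{[(4S,5R)-2,2-dimethyl-5-pentyl-1,3-dioxolan-4-yl]methyl}-1,3-dithiane
Product: 8 2-[(4S,5R)-2,2-dimethyl-5-pentyl-1,3-dioxolan-4-yl]acetaldehyde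
Conditions: I2, NaHCO3, acetone/H2O, 0 °C
Reagents that add atoms: water, O
Why: Iodine-mediated oxidative hydrolysis of the dithioacetal under bicarbonate buffer should release the aldehyde without cleaving the acetonide or causing β-elimination; the aldehyde is used at once.

Step 6
Reactants: 8 2-[(4S,5R)-2,2-dimethyl-5-pentyl-1,3-dioxolan-4-yl]acetaldehyde; 9 3-(methoxymethoxy)prop-1-ene
Product: 11 (2R,3R)-1-[(4S,5R)-2,2-dimethyl-5-pentyl-1,3-dioxolan-4-yl]-3-(methoxymethoxy)pent-4-en-2-ol, via (Z)-alkoxyallylborane 10 (not isolated)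
Conditions: 9, s-BuLi, THF, −78 °C; (−)-Ipc2BOMe; BF3·OEt2; then 8, −78 °C → rt; NaOH, H2O2
Reagents that add atoms: none
Why: Brown (Z)-γ-alkoxyallylboration through a chair Zimmerman–Traxler transition state should give the syn (threo) diol monoether, the Z geometry of the borane fixing the C-9/C-10 relative configuration and the isopinocampheyl groups from (+)-α-pinene (reagent control, si-face addition) fixing both as R, with O-10 protected and only O-9 free.

Step 7
Reactants: 11 (2R,3R)-1-[(4S,5R)-2,2-dimethyl-5-pentyl-1,3-dioxolan-4-yl]-3-(methoxymethoxy)pent-4-en-2-ol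
Product: 12 (3R,4R,6S,7R)-3-(methoxymethoxy)dodec-1-ene-4,6,7-triol
Conditions: AcOH/H2O (4:1), 40 °C
Reagents that add atoms: none
Why: Mild acid hydrolysis removes the acetonide while the less labile MOM acetal should survive, giving the 1,2,4-triol for the key step.

Step 8
Reactants: 13 octadecanenitrile
Product: 15 1,1,1-trimethoxyoctadecane, via imidate hydrochloride 14 (not isolated)
Conditions: HCl (g), MeOH (1.1 equiv), Et2O, 0 °C; then MeOH (excess), hexane, rt
Reagents that add atoms: methanol, CO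
Why: Pinner reaction of the nitrile to the imidate salt and its alcoholysis should give the orthoester that carries the C18 acyl chain at the right oxidation level.

Step 9
Reactants: 12 (3R,4R,6S,7R)-3-(methoxymethoxy)dodec-1-ene-4,6,7-triol; 15 1,1,1-trimethoxyoctadecane
Product: 18 (2S,3S,5R)-5-[(1R)-1-(methoxymethoxy)prop-2-en-1-yl]-2-pentyloxolan-3-yl octadecanoate, via cyclic orthoester 16 (not isolated), via dioxolanylium salt 17 (not isolated)
Conditions: 15 (1.3 equiv), PPTS (cat.), CH2Cl2, rt, MeOH removed in vacuo; then BF3·OEt2 (0.5 equiv), CH2Cl2, −40 → 0 °C; Et3N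
Reagents that add atoms: none
Why: Acid-catalysed exchange of 15 with the vicinal C-6/C-7 diol of 12 should give orthoester 16, BF3·OEt2 should abstract its methoxide to give the 2-heptadecyl-1,3-dioxolan-2-ylium ion 17, and the free C-9 hydroxyl should open this ion at C-6 from the back while the acyl group stays on O-7 (the former O-6 becomes the ester carbonyl oxygen), so ring closure and regiospecific stearoylation are one event. The closest known reaction type is the Lewis-acid-mediated cyclisation of 1,2,n-triols through their cyclic orthoesters and acyloxonium ions to acyloxy-substituted oxolanes and oxanes. The temporary 1,3-dioxolane ring is closed by transacetalisation, and the oxolane is closed in a 5-exo-tet mode with respect to the breaking C-6–O bond, in the fused arrangement that corresponds to the 5-endo opening of a 3,4-epoxy alcohol. The only stereocentre that changes is oxolane C2, set by stereospecific inversion of the (R)-carbinol inherited from C4 of 2-deoxy-D-ribose, while C3, C5 and C1′ are carried through with retention, which gives the 2,3-cis/2,5-trans ring. The step needs attack of O-9 on C-6 of the five-membered cation and not attack of O-6 on C-9 of an isomeric six-membered 1,3-dioxan-2-ylium ion; this should be secured by the preference of the vicinal diol for the five-membered acyloxonium ion and by the alkoxy- and vinyl-bearing C-10, which hinders and deactivates C-9 towards displacement, while attack at C-7 would need a four-membered ring.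

Step 10
Reactants: 18 (2S,3S,5R)-5-[(1R)-1-(methoxymethoxy)prop-2-en-1-yl]-2-pentyloxolan-3-yl octadecanoate; 19 7-bromohept-1-ene
Product: 21 (2S,3S,5R)-5-[(1R)-1-(methoxymethoxy)dec-9-en-1-yl]-2-pentyloxolan-3-yl octadecanoate, via B-alkyl-9-BBN adduct 20 (not isolated)
Conditions: 9-BBN-H (1.1 equiv), THF, 0 °C → rt; then 19, Pd(OAc)2 (cat.), PCy3 (cat.), K3PO4·H2O, THF, rt
Reagents that add atoms: none
Why: Anti-Markovnikov hydroboration of the only alkene present gives the primary alkylborane 20, and B-alkyl Suzuki–Miyaura alkyl–alkyl coupling with the primary bromide under Pd(OAc)2/PCy3 catalysis should join C-12 to C-13 without touching the ester or any stereocentre, the alkene of 19 being added only after the borane has been consumed.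

Step 11
Reactants: 21 (2S,3S,5R)-5-[(1R)-1-(methoxymethoxy)dec-9-en-1-yl]-2-pentyloxolan-3-yl octadecanoate
Product: 22 (2S,3S,5R)-5-[(1R)-1-hydroxydec-9-en-1-yl]-2-pentyloxolan-3-yl octadecanoate
Conditions: ZnBr2, n-PrSH, CH2Cl2, 0 °C
Reagents that add atoms: none
Why: Lewis-acid activation of the MOM acetal and capture of the methoxymethyl cation by the thiol should free the C-10 hydroxyl under conditions that leave the ester, the oxolane and the terminal alkene intact.

**Compound list**

1 | 2-deoxy-D-ribose (drawn open-chain) | O=CC[C@H](O)[C@H](O)CO | starting material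
2 | (2R,3S)-4-(1,3-dithian-2-yl)butane-1,2,3-triol | OC[C@@H](O)[C@@H](O)CC1SCCCS1 | intermediate
3 | (2R,3S)-4-(1,3-dithian-2-yl)-2,3-dihydroxybutyl 4-methylbenzenesulfonate | Cc1ccc(cc1)S(=O)(=O)OC[C@@H](O)[C@@H](O)CC1SCCCS1 | intermediate
4 | (1S)-2-(1,3-dithian-2-yl)-1-[(2R)-oxiran-2-yl]ethan-1-ol | C1O[C@H]1[C@@H](O)CC1SCCCS1 | intermediate
5 | n-butylmagnesium chloride | CCCC[Mg]Cl | starting material
6 | (2S,3R)-1-(1,3-dithian-2-yl)octane-2,3-diol | CCCCC[C@@H](O)[C@@H](O)CC1SCCCS1 | intermediate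
7 | 2-{[(4S,5R)-2,2-dimethyl-5-pentyl-1,3-dioxolan-4-yl]methyl}-1,3-dithiane | CCCCC[C@H]1OC(C)(C)O[C@H]1CC1SCCCS1 | intermediate
8 | 2-[(4S,5R)-2,2-dimethyl-5-pentyl-1,3-dioxolan-4-yl]acetaldehyde | CCCCC[C@H]1OC(C)(C)O[C@H]1CC=O | intermediate
9 | 3-(methoxymethoxy)prop-1-ene (allyl methoxymethyl ether) | C=CCOCOC | starting material
10 | [(Z)-3-(methoxymethoxy)prop-2-en-1-yl]diisopinocampheylborane (Ipc groups from (+)-α-pinene) | COCO/C=C\CB([C@@H]1C[C@@H]2C[C@H]([C@H]1C)C2(C)C)[C@@H]1C[C@@H]2C[C@H]([C@H]1C)C2(C)C | intermediate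
11 | (2R,3R)-1-[(4S,5R)-2,2-dimethyl-5-pentyl-1,3-dioxolan-4-yl]-3-(methoxymethoxy)pent-4-en-2-ol | CCCCC[C@H]1OC(C)(C)O[C@H]1C[C@@H](O)[C@H](OCOC)C=C | intermediate
12 | (3R,4R,6S,7R)-3-(methoxymethoxy)dodec-1-ene-4,6,7-triol | CCCCC[C@@H](O)[C@@H](O)C[C@@H](O)[C@H](OCOC)C=C | intermediate
13 | octadecanenitrile (stearonitrile) | CCCCCCCCCCCCCCCCCC#N | starting material
14 | methyl octadecanimidate hydrochloride | CCCCCCCCCCCCCCCCCC(=[NH2+])OC.[Cl-] | intermediate
15 | 1,1,1-trimethoxyoctadecane (trimethyl orthostearate) | CCCCCCCCCCCCCCCCCC(OC)(OC)OC | intermediate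
16 | (2R,3R)-1-[(4S,5R)-2-heptadecyl-2-methoxy-5-pentyl-1,3-dioxolan-4-yl]-3-(methoxymethoxy)pent-4-en-2-ol (both epimers at the orthoester carbon) | CCCCC[C@H]1OC(CCCCCCCCCCCCCCCCC)(OC)O[C@H]1C[C@@H](O)[C@H](OCOC)C=C | intermediate
17 | (4S,5R)-2-heptadecyl-4-[(2R,3R)-2-hydroxy-3-(methoxymethoxy)pent-4-en-1-yl]-5-pentyl-1,3-dioxolan-2-ylium methoxytrifluoroborate | CCCCC[C@H]1OC(CCCCCCCCCCCCCCCCC)=[O+][C@H]1C[C@@H](O)[C@H](OCOC)C=C.CO[B-](F)(F)F | intermediate
18 | (2S,3S,5R)-5-[(1R)-1-(methoxymethoxy)prop-2-en-1-yl]-2-pentyloxolan-3-yl octadecanoate | C=C[C@@H](OCOC)[C@H]1C[C@H](OC(=O)CCCCCCCCCCCCCCCCC)[C@H](CCCCC)O1 | intermediate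
19 | 7-bromohept-1-ene | C=CCCCCCBr | starting material
20 | (2S,3S,5R)-5-[(1R)-3-(9-borabicyclo[3.3.1]nonan-9-yl)-1-(methoxymethoxy)propyl]-2-pentyloxolan-3-yl octadecanoate | C(C[C@@H](OCOC)[C@H]1C[C@H](OC(=O)CCCCCCCCCCCCCCCCC)[C@H](CCCCC)O1)B1C2CCCC1CCC2 | intermediate
21 | (2S,3S,5R)-5-[(1R)-1-(methoxymethoxy)dec-9-en-1-yl]-2-pentyloxolan-3-yl octadecanoate | C=CCCCCCCC[C@@H](OCOC)[C@H]1C[C@H](OC(=O)CCCCCCCCCCCCCCCCC)[C@H](CCCCC)O1 | intermediate
22 | (2S,3S,5R)-5-[(1R)-1-hydroxydec-9-en-1-yl]-2-pentyloxolan-3-yl octadecanoate (CNP0171131.1) | C=CCCCCCCC[C@@H](O)[C@H]1C[C@H](OC(=O)CCCCCCCCCCCCCCCCC)[C@H](CCCCC)O1 | target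

**Step count and risks**

Total step count: 11. Longest linear sequence: 10 steps (steps 1–7 and 9–11 from 2-deoxy-D-ribose; step 8 is a one-step branch).

Most likely to fail, first: step 9. The orthoester may migrate to the C-7/C-9 oxygens so that O-6 closes onto C-9 and gives a diastereomeric oxolane, or the Lewis acid may activate the MOM acetal next to the free C-9 hydroxyl and tie both oxygens into a cyclic formal. The fallback replaces the acyloxonium ion by a cyclic sulfate, which cannot migrate, and adds the ester afterwards. It sets out from 11 and comes back at 18. The C-9 hydroxyl of 11 is silylated (TBSOTf, 2,6-lutidine) to tert-butyl({(2R,3R)-1-[(4S,5R)-2,2-dimethyl-5-pentyl-1,3-dioxolan-4-yl]-3-(methoxymethoxy)pent-4-en-2-yl}oxy)dimethylsilane F1. The acetonide is cleaved (PPTS, MeOH) to the diol (3R,4R,6S,7R)-4-[(tert-butyldimethylsilyl)oxy]-3-(methoxymethoxy)dodec-1-ene-6,7-diol F2. The diol is converted with 1,1′-sulfonyldiimidazole and NaH (THF) to the 6,7-cyclic sulfate F3. Fluoride (TBAF, THF) then frees the C-9 alkoxide, which should open the cyclic sulfate at C-6 with inversion to the tetrabutylammonium oxolan-3-yl sulfate F4. Acid hydrolysis (cat. H2SO4, H2O, THF) gives (2S,3S,5R)-5-[(1R)-1-(methoxymethoxy)prop-2-en-1-yl]-2-pentyloxolan-3-ol F5. Acylation with stearoyl chloride (pyridine, DMAP) gives 18.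

Second: step 10. Transmetalation of the alkylborane may be slow and the alkylpalladium intermediate may undergo β-hydride elimination, or residual 9-BBN-H may hydroborate the alkene of 19. The fallback makes the same C-12–C-13 bond with a copper-catalysed Grignard coupling. It sets out from 18 and comes back at 21. Hydroboration and mild oxidation (9-BBN-H, THF; NaBO3·4H2O) should give the primary alcohol (2S,3S,5R)-5-[(1R)-3-hydroxy-1-(methoxymethoxy)propyl]-2-pentyloxolan-3-yl octadecanoate F6. Appel iodination (I2, PPh3, imidazole, CH2Cl2) gives the iodide (2S,3S,5R)-5-[(1R)-3-iodo-1-(methoxymethoxy)propyl]-2-pentyloxolan-3-yl octadecanoate F7. Coupling with hept-6-en-1-ylmagnesium bromide F8 (made from 19 and Mg) under Li2CuCl4 catalysis (THF, −30 → 0 °C), conditions that spare the ester at low temperature, gives 21.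

Third: step 6. Facial selectivity may erode if the chiral borane and the β-alkoxy aldehyde are mismatched, the aldehyde may undergo β-elimination, or the alkoxyallylborane may isomerise before it adds. The fallback sets the same two centres by an auxiliary-controlled aldol reaction. It sets out from 8 and comes back at 11. (4S)-4-Benzyl-3-[(methoxymethoxy)acetyl]-1,3-oxazolidin-2-one F9 (from (4S)-4-benzyl-1,3-oxazolidin-2-one and (methoxymethoxy)acetyl chloride) is enolised (Bu2BOTf, Et3N, CH2Cl2, −78 °C) and added to 8 in an Evans syn-aldol reaction to give (4S)-4-benzyl-3-[(2S,3R)-4-[(4S,5R)-2,2-dimethyl-5-pentyl-1,3-dioxolan-4-yl]-3-hydroxy-2-(methoxymethoxy)butanoyl]-1,3-oxazolidin-2-one F10. LiBH4 (THF, MeOH, 0 °C) removes the auxiliary to give (2R,3R)-4-[(4S,5R)-2,2-dimethyl-5-pentyl-1,3-dioxolan-4-yl]-2-(methoxymethoxy)butane-1,3-diol F11. Selective oxidation of the primary hydroxyl (TEMPO, PhI(OAc)2, CH2Cl2) gives (2S,3R)-4-[(4S,5R)-2,2-dimethyl-5-pentyl-1,3-dioxolan-4-yl]-3-hydroxy-2-(methoxymethoxy)butanal F12. Wittig methylenation with methylidenetriphenylphosphorane F13 (from Ph3PCH3Br and KHMDS, THF, −78 → 0 °C) gives 11.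

Further compounds
F1 | step 9 | tert-butyl({(2R,3R)-1-[(4S,5R)-2,2-dimethyl-5-pentyl-1,3-dioxolan-4-yl]-3-(methoxymethoxy)pent-4-en-2-yl}oxy)dimethylsilane | CCCCC[C@H]1OC(C)(C)O[C@H]1C[C@@H](O[Si](C)(C)C(C)(C)C)[C@H](OCOC)C=C
F2 | step 9 | (3R,4R,6S,7R)-4-[(tert-butyldimethylsilyl)oxy]-3-(methoxymethoxy)dodec-1-ene-6,7-diol | CCCCC[C@@H](O)[C@@H](O)C[C@@H](O[Si](C)(C)C(C)(C)C)[C@H](OCOC)C=C
F3 | step 9 | 6,7-cyclic sulfate of F2: (4S,5R)-4-[(2R,3R)-2-[(tert-butyldimethylsilyl)oxy]-3-(methoxymethoxy)pent-4-en-1-yl]-5-pentyl-1,3,2-dioxathiolane 2,2-dioxide | CCCCC[C@H]1OS(=O)(=O)O[C@H]1C[C@@H](O[Si](C)(C)C(C)(C)C)[C@H](OCOC)C=C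
F4 | step 9 | tetrabutylammonium (2S,3S,5R)-5-[(1R)-1-(methoxymethoxy)prop-2-en-1-yl]-2-pentyloxolan-3-yl sulfate | C=C[C@@H](OCOC)[C@H]1C[C@H](OS(=O)(=O)[O-])[C@H](CCCCC)O1.CCCC[N+](CCCC)(CCCC)CCCC
F5 | step 9 | (2S,3S,5R)-5-[(1R)-1-(methoxymethoxy)prop-2-en-1-yl]-2-pentyloxolan-3-ol | C=C[C@@H](OCOC)[C@H]1C[C@H](O)[C@H](CCCCC)O1
F6 | step 10 | (2S,3S,5R)-5-[(1R)-3-hydroxy-1-(methoxymethoxy)propyl]-2-pentyloxolan-3-yl octadecanoate | OCC[C@@H](OCOC)[C@H]1C[C@H](OC(=O)CCCCCCCCCCCCCCCCC)[C@H](CCCCC)O1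
F7 | step 10 | (2S,3S,5R)-5-[(1R)-3-iodo-1-(methoxymethoxy)propyl]-2-pentyloxolan-3-yl octadecanoate | ICC[C@@H](OCOC)[C@H]1C[C@H](OC(=O)CCCCCCCCCCCCCCCCC)[C@H](CCCCC)O1
F8 | step 10 | hept-6-en-1-ylmagnesium bromide | C=CCCCCC[Mg]Br
F9 | step 6 | (4S)-4-benzyl-3-[(methoxymethoxy)acetyl]-1,3-oxazolidin-2-one | COCOCC(=O)N1[C@@H](Cc2ccccc2)COC1=O
F10 | step 6 | (4S)-4-benzyl-3-[(2S,3R)-4-[(4S,5R)-2,2-dimethyl-5-pentyl-1,3-dioxolan-4-yl]-3-hydroxy-2-(methoxymethoxy)butanoyl]-1,3-oxazolidin-2-one | CCCCC[C@H]1OC(C)(C)O[C@H]1C[C@@H](O)[C@H](OCOC)C(=O)N1[C@@H](Cc2ccccc2)COC1=O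
F11 | step 6 | (2R,3R)-4-[(4S,5R)-2,2-dimethyl-5-pentyl-1,3-dioxolan-4-yl]-2-(methoxymethoxy)butane-1,3-diol | CCCCC[C@H]1OC(C)(C)O[C@H]1C[C@@H](O)[C@H](OCOC)CO
F12 | step 6 | (2S,3R)-4-[(4S,5R)-2,2-dimethyl-5-pentyl-1,3-dioxolan-4-yl]-3-hydroxy-2-(methoxymethoxy)butanal | CCCCC[C@H]1OC(C)(C)O[C@H]1C[C@@H](O)[C@H](OCOC)C=O
F13 | step 6 | methylidenetriphenylphosphorane | C=P(c1ccccc1)(c1ccccc1)c1ccccc1
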